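## Structural features

The target, 8-(3,4-dimethoxyphenyl)-2,6-dimethoxynaphthalene-1,4-dione, is a 1,4-naphthoquinone. Ring A is the quinone ring C1(=O)–C2(OMe)=C3H–C4(=O), fused through C4a and C8a to the benzo ring B (C5–C8). Ring B carries a methoxy group at C6 and, at C8, a 3,4-dimethoxyphenyl ring (ring C) joined by a biaryl bond. There is no stereocentre, and ring C has no ortho substituent, so the biaryl axis should rotate freely and no stereochemical question arises. The fragile elements are the quinone (reductants, nucleophiles, strong base), the C2 methoxy group (a vinylogous ester that can be exchanged or hydrolysed) and the electron-rich ring C (electrophiles, strong oxidants). The real difficulty is positional: ring B is 1,2,3,5-tetrasubstituted with the C6 methoxy meta to the C8 aryl, and the unsymmetrical ring A must be oriented so that the carbonyl next to C2–OMe (C1) is the one peri to the aryl group. The key step exploits the fact that ring B can be read as three two-carbon units, C4a–C5, C6–C7 and C8–C8a, the first and third already linked by the four ring-A carbons C1–C4, so a tethered diyne and a two-carbon methoxyalkyne build both carbocycles at once. The C1 carbonyl this places next to C8a makes C2 the only enolisable position, so the oxygen atoms still missing at C2 and C4 can be added afterwards without positional ambiguity.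

## Logic of the disconnections

**14 to 13.** The O–CH3 bond on the C2 oxygen is cut first, because the vinylogous ester is the most labile group and is best made last. This reveals 13, whose three ring-A oxygens already sit on C1, C2 and C4. The forward step must etherify the C2 oxygen and not the C4 oxygen of the tautomeric ortho-quinone form. A reversible, acid-catalysed etherification meets this better than an irreversible alkylation of the ambident anion.

**13 to 11.** The C2–O and C4–O bonds and two degrees of unsaturation of ring A are removed. Ring A becomes a saturated three-carbon chain with a single ketone at C1, and no quinone has to pass through the metal-catalysed step. The forward oxidation must begin at C2, the only enolisable carbon of 11, continue at benzylic C4, and stop before ring A is cleaved.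

**11 to 7 and 10.** The bonds C4a–C8a, C5–C6 and C7–C8 are cut, which opens ring B and ring A together. The gain is the largest of the route: a bicyclic, tetrasubstituted arene becomes an acyclic diyne and a two-carbon alkyne. The forward step must favour cross-cycloaddition over self-trimerisation and must place the methoxy-bearing carbon of 10 on C5, away from the aryl-bearing C8.

**7 to 3 and 4.** The bond between the ketone carbon and the aryl-substituted alkyne is cut. This divides 7 into two pieces of similar size, each one step or less from a commercial compound. The forward step must stop at the ketone and must tolerate the free terminal alkyne of 3. No silyl protecting group is planned, since it would cost two steps and require a desilylation next to a Michael-accepting ynone.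

**3 to 1.** The amide C–N bond is cut, leading back to commercial 1. The only demand is an activation that leaves the terminal alkyne untouched.

**10 to 8.** The triple bond is traced back to two β-eliminations (loss of methanol and of hydrogen chloride) from commercial 8. The forward step needs a strong amide base and careful handling of a volatile, heat-sensitive product.

## Other disconnections considered

**Alternative 1:** Ring B is cut at C4a–C5 and C8–C8a. In the forward direction the unsubstituted double bond of 2-methoxy-1,4-benzoquinone A1 would add thermally to (E)-1-(3,4-dimethoxyphenyl)-3-(tert-butyldimethylsilyloxy)buta-1,3-diene A2 in a Diels–Alder reaction. The product would be the cis-fused endo adduct A3, which must then be dehydrogenated to the naphthoquinone, desilylated and O-methylated at C6.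
- In favour: the chemistry is classical and metal-free, and A2 is two routine steps from commodity chemicals. The regiochemistry has a sound electronic basis: the C2 methoxy makes the C4 carbonyl a vinylogous ester, so the C1 carbonyl directs, and the nucleophilic CH2 terminus of A2 should bond to C4a.
- Against: three stereocentres are made only to be erased, a silyl enol ether must survive the cycloaddition, and oxidation-level adjustment plus a silyl-to-methyl exchange are needed afterwards. The orientation rests on an electronic bias that would have to be confirmed on this pair.
- Comparison: the step count is about equal. The alternative is better in reagent handling (no NaNH2 in liquid ammonia, no volatile ynol ether, no ruthenium) and in carrying the quinone oxygens and the C2 methoxy from the start, which avoids the strongly basic autoxidation. The chosen plan is better in delivering ring B already aromatic with the C6 methoxy in place and in having no stereochemical or protecting-group bookkeeping. Overall this alternative is at least the equal of the chosen plan in robustness.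

**Alternative 2:** Ring C is cut at C1'–C2' and C5'–C6'. Forward, CoBr2(dppe) reduced by zinc in the presence of ZnI2 (monovalent cobalt) would join 8-ethynyl-1,2,4,6-tetramethoxynaphthalene A4 and 2,3-dimethoxybuta-1,3-diene A5 in a neutral Diels–Alder reaction. The product would be the 1,4-cyclohexadiene A6, to be aromatised with DDQ and then oxidatively demethylated to the quinone.
- In favour: the diene is symmetrical, so the key step has no regiochemical question, and the cyclohexadiene aromatises easily. On this point it is better than the chosen plan.
- Against: the key step builds the simplest ring of the molecule, which is available ready-made, and forms a biaryl that a cross-coupling would make directly. All the real difficulty (the penta-substituted naphthalene with a peri ethynyl group) is moved into A4, which needs a long preparation. The final oxidative demethylation of a 1,2,4-trimethoxynaphthalene can give the ortho-quinone as well as the para-quinone and must spare ring C.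
- Comparison: the chosen plan spends its key step on the hard part (rings A and B and their substitution pattern) and is clearly shorter. The alternative wins only on the regiochemical certainty of its own key step.

**Alternative 3:** Ring B is cut at C4a–C5. Forward, one-electron oxidation (at an anode, or with DDQ and 2,6-lutidine) of (Z)-1-[2-(benzyloxy)-3-methoxyphenyl]-1-(3,4-dimethoxyphenyl)-3-methoxybuta-1,3-diene A7 would give an enol ether radical cation. Its CH2 terminus would attack the ring-A carbon para to the methoxy group, and loss of a second electron and two protons would give 1-(benzyloxy)-8-(3,4-dimethoxyphenyl)-2,6-dimethoxynaphthalene A8. Debenzylation and para-oxidation of the resulting 1-naphthol would finish the synthesis.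
- In favour: every oxygen is already on the right carbon, the attacked arene position is activated, and the endgame is mild and unambiguous because C4 is the only free para position. On the endgame it is better than the chosen plan.
- Against: A7 needs a stereodefined trisubstituted alkene bearing two different electron-rich aryl groups next to an acid-sensitive 2-methoxydiene, which is a multi-step problem. Under radical-cation conditions alkene isomerisation could let ring C compete as the nucleophile and give an isomeric naphthalene. The cyclisation is the least precedented of the three key steps for this substrate class.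
- Comparison: structurally it forms one ring and one bond where the chosen key step forms two rings and three bonds. Mechanistically it depends on which π-system is oxidised first, whereas the cycloaddition depends on a steric preference. The chosen plan is shorter overall.

Key step: step 4

Remarks on the design: checking the atom mapping (C4a≡C5 and C8≡C8a from the diyne, C6≡C7 from the methoxyalkyne, C1–C4 as tether) against the target confirms the constitutions of 7, 10 and 11, so no structural correction is needed. Two changes were made to the obvious execution. The terminal alkyne of the acid fragment is carried unprotected. The final O-methylation is run under reversible acid catalysis instead of with MeI and Ag2O, which can alkylate the other oxygen. Cp* is η5-pentamethylcyclopentadienyl and cod is cycloocta-1,5-diene.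

## Route

Step 1
Reactants: 1 hex-5-ynoic acid
Product: 3 N-methoxy-N-methylhex-5-ynamide, via acyl imidazolide 2 (not isolated)
Conditions: CDI (1.1 equiv), CH2Cl2, 0 °C → rt; then MeNHOMe·HCl (1.2 equiv), rt
Reagents that add atoms: N,O-dimethylhydroxylamine hydrochloride, CNOC.Cl
Why: Activation of the acid as its acyl imidazolide (loss of CO2 and imidazole) followed by aminolysis is a standard Weinreb amide synthesis and does not touch the terminal alkyne. The amide is chosen because it later stops acetylide addition at the ketone stage.

Step 2
Reactants: 3 N-methoxy-N-methylhex-5-ynamide; 4 4-ethynyl-1,2-dimethoxybenzene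
Product: 7 1-(3,4-dimethoxyphenyl)octa-1,7-diyn-3-one, via lithium arylacetylide 5 (not isolated), via lithium hemiaminal adduct 6 (not isolated)
Conditions: 4 (1.3 equiv), n-BuLi (1.25 equiv), THF, −78 °C; then 3, −78 → 0 °C; then cold 1 M HCl
Reagents that add atoms: none
Why: Weinreb ketone synthesis: acetylide 5 adds once to 3 to give the chelated tetrahedral adduct 6, which collapses to the ynone only on quench, so no tertiary alcohol can form. An arylacetylide is a weaker base than the alkylacetylide that deprotonation of the terminal C–H of 3 would give, so proton transfer should be unfavourable and no silyl protection is needed. The acidic quench protonates the released amine and so prevents its conjugate addition to 7.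

Step 3
Reactants: 8 chloroacetaldehyde dimethyl acetal (2-chloro-1,1-dimethoxyethane)
Product: 10 methoxyacetylene, via sodium methoxyacetylide 9 (not isolated)
Conditions: NaNH2 (3.1 equiv), liq. NH3, −33 °C; NH3 evaporated under N2; then cold sat. aq. NaCl, −70 → 20 °C, product distilled into a −78 °C trap and kept as a cold solution in ClCH2CH2Cl
Reagents that add atoms: none
Why: Double β-elimination by amide base (loss of methanol, then of hydrogen chloride) gives the ynol ether, held as its sodium acetylide 9 until protonation by water; this is the classical preparation of alkoxyacetylenes from chloroacetals. The product is volatile and heat-sensitive, so it is distilled straight into a cold trap and used the same day.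

Step 4
Reactants: 7 1-(3,4-dimethoxyphenyl)octa-1,7-diyn-3-one; 10 methoxyacetylene
Product: 11 8-(3,4-dimethoxyphenyl)-6-methoxy-3,4-dihydronaphthalen-1(2H)-one
Conditions: Cp*RuCl(cod) (5 mol %, divalent ruthenium), 10 (4 equiv), ClCH2CH2Cl, 0 → 20 °C, closed vessel, Ar, 7 added slowly by syringe pump
Reagents that add atoms: none
Why: Known reaction type: Cp*RuCl(cod)-catalysed [2+2+2] cycloaddition of an α,ω-diyne with a terminal alkyne, here with an ynol ether as the less usual two-carbon partner. After loss of cod, divalent ruthenium binds both alkynes of 7 and couples them oxidatively; this forms C4a–C8a and closes ring A as a six-membered carbocycle fused to a catalyst-bound ruthenacycle (tetravalent ruthenium) whose metal-bound carbons are C5 (H) and C8 (aryl). Alkyne 10 then inserts on the unhindered Ru–C5 side, forming C5–C6, and reductive elimination forms C7–C8, closes ring B directly as a benzene ring and returns divalent ruthenium. Ring A is thus closed by metal-mediated oxidative coupling through the four-atom tether and ring B by insertion and reductive elimination; no stereocentre is created. Two selectivities are needed. Chemoselectivity (cross-cycloaddition over self-trimerisation of either alkyne) is secured by the intramolecular first step and by adding 7 slowly to an excess of 10. Regioselectivity (methoxy at C6, meta to the aryl group) is secured by the substrate: the aryl group and the Cp* ligand shield C8, so the substituted carbon of 10 goes to C5 and its CH terminus ends up next to C8, the usual meta outcome for diynes with one substituted terminus, and the polarity of the partners (nucleophilic CH terminus of the ynol ether, electrophilic β-carbon C8 of the ynone) points the same way. The conjugated C1 ketone is a spectator here and is kept as the handle for step 5.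

Step 5
Reactants: 11 8-(3,4-dimethoxyphenyl)-6-methoxy-3,4-dihydronaphthalen-1(2H)-one
Product: 13 8-(3,4-dimethoxyphenyl)-2-hydroxy-6-methoxynaphthalene-1,4-dione, via dihydronaphthalene-1,2-dione 12 (not isolated)
Conditions: O2 (1 atm), KOtBu (4 equiv), t-BuOH, 30 °C; then 1 M HCl
Reagents that add atoms: oxygen, O=O
Why: Base-mediated autoxidation of a 1-tetralone to a 2-hydroxy-1,4-naphthoquinone (known reaction type): the potassium enolate, which can form only toward C2, is oxygenated by O2 to give diketone 12. Compound 12 enolises toward C3–C4 to an aromatic catecholate, and a second oxygenation at C4 with loss of water gives the quinone, which is shielded from further attack as its delocalised potassium salt until acidification. The aryl methyl ethers and the biaryl are inert to these conditions.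

Step 6
Reactants: 13 8-(3,4-dimethoxyphenyl)-2-hydroxy-6-methoxynaphthalene-1,4-dione
Product: 14 8-(3,4-dimethoxyphenyl)-2,6-dimethoxynaphthalene-1,4-dione
Conditions: MeOH, conc. HCl (cat.), reflux
Reagents that add atoms: methanol, CO
Why: Acid-catalysed etherification of the vinylogous acid (addition of methanol at C2, loss of water) is reversible, so the outcome is under thermodynamic control and should favour the para-quinone ether 14 over the isomeric 4-methoxy-1,2-quinone. An irreversible alkylation of the ambident anion (MeI with Ag2O) is avoided for that reason, and the aryl methyl ethers are stable to the acid.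

## Compound list

1 | hex-5-ynoic acid | C#CCCCC(=O)O | starting material
2 | 1-(1H-imidazol-1-yl)hex-5-yn-1-one (acyl imidazolide) | C#CCCCC(=O)n1ccnc1 | intermediate
3 | N-methoxy-N-methylhex-5-ynamide | C#CCCCC(=O)N(C)OC | intermediate
4 | 4-ethynyl-1,2-dimethoxybenzene | COc1ccc(C#C)cc1OC | starting material
5 | lithium (3,4-dimethoxyphenyl)acetylide | [Li]C#Cc1ccc(OC)c(OC)c1 | intermediate
6 | lithium 1-(3,4-dimethoxyphenyl)-3-[methoxy(methyl)amino]octa-1,7-diyn-3-olate (racemic) | C#CCCCC(O[Li])(C#Cc1ccc(OC)c(OC)c1)N(C)OC | intermediate
7 | 1-(3,4-dimethoxyphenyl)octa-1,7-diyn-3-one | COc1ccc(C#CC(=O)CCCC#C)cc1OC | intermediate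
8 | chloroacetaldehyde dimethyl acetal (2-chloro-1,1-dimethoxyethane) | COC(CCl)OC | starting material
9 | sodium methoxyacetylide | [Na]C#COC | intermediate
10 | methoxyacetylene | COC#C | intermediate
11 | 8-(3,4-dimethoxyphenyl)-6-methoxy-3,4-dihydronaphthalen-1(2H)-one | O=C1CCCc2cc(OC)cc(-c3ccc(OC)c(OC)c3)c12 | intermediate
12 | 8-(3,4-dimethoxyphenyl)-6-methoxy-3,4-dihydronaphthalene-1,2-dione | O=C1C(=O)CCc2cc(OC)cc(-c3ccc(OC)c(OC)c3)c12 | intermediate
13 | 8-(3,4-dimethoxyphenyl)-2-hydroxy-6-methoxynaphthalene-1,4-dione | OC1=CC(=O)c2cc(OC)cc(-c3ccc(OC)c(OC)c3)c2C1=O | intermediate
14 | 8-(3,4-dimethoxyphenyl)-2,6-dimethoxynaphthalene-1,4-dione | COC1=CC(=O)c2cc(OC)cc(-c3ccc(OC)c(OC)c3)c2C1=O | target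

## Step count and least certain steps

Total step count: 6. Longest linear sequence: 5 steps (steps 1, 2, 4, 5 and 6); step 3 is a one-step branch.

**Step 4 (key step).** The ynol ether may oligomerise or deactivate the catalyst faster than it is inserted. Oxidative coupling of a 1,7-diyne is slower than that of a 1,6-diyne, so self-trimerisation of 7 can compete. The insertion could also lose regioselectivity if the aryl group shields C8 less than expected. The fallback keeps the ring construction but brings in the C6 oxygen differently, through a robust, non-volatile alkyne partner. Setting out from 7, cycloaddition with commercial 2-ethynyl-4,4,5,5-tetramethyl-1,3,2-dioxaborolane under Cp*RuCl(cod) catalysis (a known partner class for this catalyst) should give 8-(3,4-dimethoxyphenyl)-6-(4,4,5,5-tetramethyl-1,3,2-dioxaborolan-2-yl)-3,4-dihydronaphthalen-1(2H)-one F1, with the boryl group meta to the aryl group by the same steric argument. Oxidation of the C–B bond (NaBO3·4H2O, THF/H2O) should give 8-(3,4-dimethoxyphenyl)-6-hydroxy-3,4-dihydronaphthalen-1(2H)-one F2. O-methylation (MeI, K2CO3, acetone) comes back to the route at 11. This fallback does not help if the diyne coupling itself is the failing event.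

**Step 5.** The oxidation may run on to cleavage of ring A at the 1,2-dicarbonyl stage, or stall before the second oxygenation. The enolate may also condense with diketone 12. The fallback fixes the C2 substituent through the ketone α-position and avoids base and O2 altogether. Setting out from 11, α,α-dibromination with PhNMe3Br3 (2.1 equiv, THF), which spares the electron-rich rings, should give 2,2-dibromo-8-(3,4-dimethoxyphenyl)-6-methoxy-3,4-dihydronaphthalen-1(2H)-one F3. Dehydrobromination and tautomerisation with DBU in MeCN should give 2-bromo-8-(3,4-dimethoxyphenyl)-6-methoxynaphthalen-1-ol F4. Teuber oxidation at the free para position C4 with (KSO3)2NO (Fremy's salt, KH2PO4, acetone/H2O) should give 2-bromo-8-(3,4-dimethoxyphenyl)-6-methoxynaphthalene-1,4-dione F5. Addition–elimination with NaOMe in MeOH at 0 °C comes back to the route directly at 14.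

**Step 2.** Proton transfer from the terminal alkyne of 3 to acetylide 5 could lead to self-acylation of 3, and an insufficiently acidic quench would allow conjugate addition of the released amine to the ynone. The fallback replaces acylation by a faster carbonyl addition followed by oxidation. Setting out from 3, reduction with i-Bu2AlH (THF, −78 °C) should give hex-5-ynal F6. Addition of acetylide 5 at −78 °C, where aldehyde addition far outruns proton transfer, should give racemic 1-(3,4-dimethoxyphenyl)octa-1,7-diyn-3-ol F7. Oxidation of the propargylic alcohol with MnO2 in CH2Cl2 comes back to the route at 7.

**Step 6.** Conversion may stay incomplete because the etherification is an equilibrium, and the kinetically formed ortho-quinone ether may isomerise only slowly. The fallback replaces etherification by substitution on a haloquinone. Setting out from 13, treatment with SOCl2 at reflux should give 2-chloro-8-(3,4-dimethoxyphenyl)-6-methoxynaphthalene-1,4-dione F8. Addition–elimination with NaOMe in MeOH at 0 °C comes back to the route at 14.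

## Further compounds

F1 | step 4 | 8-(3,4-dimethoxyphenyl)-6-(4,4,5,5-tetramethyl-1,3,2-dioxaborolan-2-yl)-3,4-dihydronaphthalen-1(2H)-one | O=C1CCCc2cc(B3OC(C)(C)C(C)(C)O3)cc(-c4ccc(OC)c(OC)c4)c12
F2 | step 4 | 8-(3,4-dimethoxyphenyl)-6-hydroxy-3,4-dihydronaphthalen-1(2H)-one | O=C1CCCc2cc(O)cc(-c3ccc(OC)c(OC)c3)c12
F3 | step 5 | 2,2-dibromo-8-(3,4-dimethoxyphenyl)-6-methoxy-3,4-dihydronaphthalen-1(2H)-one | O=C1C(Br)(Br)CCc2cc(OC)cc(-c3ccc(OC)c(OC)c3)c12
F4 | step 5 | 2-bromo-8-(3,4-dimethoxyphenyl)-6-methoxynaphthalen-1-ol | Oc1c(Br)ccc2cc(OC)cc(-c3ccc(OC)c(OC)c3)c12
F5 | step 5 | 2-bromo-8-(3,4-dimethoxyphenyl)-6-methoxynaphthalene-1,4-dione | BrC1=CC(=O)c2cc(OC)cc(-c3ccc(OC)c(OC)c3)c2C1=O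
F6 | step 2 | hex-5-ynal | C#CCCCC=O
F7 | step 2 | 1-(3,4-dimethoxyphenyl)octa-1,7-diyn-3-ol (racemic) | C#CCCCC(O)C#Cc1ccc(OC)c(OC)c1
F8 | step 6 | 2-chloro-8-(3,4-dimethoxyphenyl)-6-methoxynaphthalene-1,4-dione | ClC1=CC(=O)c2cc(OC)cc(-c3ccc(OC)c(OC)c3)c2C1=O
A1 | alternative 1 | 2-methoxy-1,4-benzoquinone | COC1=CC(=O)C=CC1=O
A2 | alternative 1 | (E)-1-(3,4-dimethoxyphenyl)-3-(tert-butyldimethylsilyloxy)buta-1,3-diene | COc1ccc(/C=C/C(=C)O[Si](C)(C)C(C)(C)C)cc1OC
A3 | alternative 1 | endo cycloadduct, cis-fused 8-(3,4-dimethoxyphenyl)-6-(tert-butyldimethylsilyloxy)-2-methoxy-4a,5,8,8a-tetrahydronaphthalene-1,4-dione (racemic, relative configuration shown) | COC1=CC(=O)[C@H]2CC(O[Si](C)(C)C(C)(C)C)=C[C@@H](c3ccc(OC)c(OC)c3)[C@H]2C1=O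
A4 | alternative 2 | 8-ethynyl-1,2,4,6-tetramethoxynaphthalene | C#Cc1cc(OC)cc2c(OC)cc(OC)c(OC)c12
A5 | alternative 2 | 2,3-dimethoxybuta-1,3-diene | C=C(OC)C(=C)OC
A6 | alternative 2 | 8-(4,5-dimethoxycyclohexa-1,4-dien-1-yl)-1,2,4,6-tetramethoxynaphthalene | COC1=C(OC)CC(=CC1)c1cc(OC)cc2c(OC)cc(OC)c(OC)c12
A7 | alternative 3 | (Z)-1-[2-(benzyloxy)-3-methoxyphenyl]-1-(3,4-dimethoxyphenyl)-3-methoxybuta-1,3-diene | C=C(OC)/C=C(\c1cccc(OC)c1OCc1ccccc1)c1ccc(OC)c(OC)c1
A8 | alternative 3 | 1-(benzyloxy)-8-(3,4-dimethoxyphenyl)-2,6-dimethoxynaphthalene | COc1ccc2cc(OC)cc(-c3ccc(OC)c(OC)c3)c2c1OCc1ccccc1
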